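**Retrosynthetic overview**
1. The ester end is built first: succinic anhydride 1 + benzyl alcohol 2 → half-ester 3, then with N-hydroxyphthalimide 4 → redox-active ester 5 (C1–C3 of the acyl chain plus the benzyl group).
2. Key disconnection C3–C4 (new step): the •CH2CH2CO2Bn unit from 5 is joined to the chain end reached by nickel chain walking from commercial (Z)-tricos-9-ene 6, giving benzyl hexacosanoate 7 directly (C3 + C23 = C26).
3. No ring is formed (the phenyl ring is bought with 2) and there is no stereocentre. The benzyl ester is installed first and no hydrogenolytic step follows.

Assumption: the target has no stereocentre or stereogenic double bond, so "single enantiomer" is taken to mean the achiral compound as drawn.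

**Route**

Step 1
Reactants: 1 succinic anhydride; 2 benzyl alcohol
Product: 3 4-(benzyloxy)-4-oxobutanoic acid (monobenzyl succinate)
Conditions: 1 (1.1 equiv), 4-(dimethylamino)pyridine (5 mol%), toluene, 80 °C, 6 h; extract into aq. NaHCO3, acidify with HCl
Reagents that add atoms: none
Why: Catalysed alcoholysis (ring-opening nucleophilic acyl substitution) of a cyclic anhydride stops at the half-ester because the carboxylic acid formed cannot acylate a second alcohol without a dehydrating agent, and no stereocentre is involved.

Step 2
Reactants: 3 4-(benzyloxy)-4-oxobutanoic acid; 4 N-hydroxyphthalimide
Product: 5 benzyl 1,3-dioxoisoindolin-2-yl butanedioate (N-acyloxyphthalimide redox-active ester of 3)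
Conditions: N,N'-diisopropylcarbodiimide (1.1 equiv), 4-(dimethylamino)pyridine (10 mol%), CH2Cl2, 0 °C to rt, 3 h
Reagents that add atoms: none
Why: Steglich-type carbodiimide esterification of the acid with the acidic N–OH group is the standard route to N-acyloxyphthalimides and leaves the benzyl ester untouched.

Step 3
Reactants: 5 benzyl 1,3-dioxoisoindolin-2-yl butanedioate; 6 (Z)-tricos-9-ene
Product: 7 benzyl hexacosanoate
Conditions: NiBr2(MeOCH2CH2OMe) (10 mol%), bathocuproine (12 mol%), (EtO)2MeSiH (2.5 equiv), KF (20 mol%, initiator), THF/N,N-dimethylacetamide 2:1, 40 °C, 5 (1.6 equiv) added over 8 h; aq. NH4Cl work-up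
Reagents that add atoms: none
Why: Proposed new method: nickel-hydride chain-walking (remote, ω-selective) decarboxylative hydroalkylation of an unactivated internal alkene with an N-acyloxyphthalimide, in which the bathocuproine-ligated monovalent nickel hydride made from NiBr2 and the silane adds across C9=C10 of 6, the 2,9-dimethyl groups of the ligand favour fast β-hydride elimination/re-insertion so nickel walks to the unhindered chain end (both directions give the same n-tricosyl–nickel, so alkene position and geometry do not matter), this primary alkylnickel reduces the slowly added 5 by single-electron transfer to release CO2, phthalimidate and the radical •CH2CH2CO2Bn, radical capture gives a trivalent dialkylnickel that reductively eliminates the C3–C4 bond, and the silane converts nickel phthalimidate back to the hydride; the closest known reaction types are nickel-hydride remote hydroalkylation of internal alkenes with alkyl halides and nickel-hydride decarboxylative anti-Markovnikov hydroalkylation of terminal alkenes with redox-active esters, and no stereocentre is created.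

**Compound list**
1 | succinic anhydride (oxolane-2,5-dione) | O=C1CCC(=O)O1 | starting material
2 | benzyl alcohol | OCc1ccccc1 | starting material
3 | 4-(benzyloxy)-4-oxobutanoic acid (monobenzyl succinate) | OC(=O)CCC(=O)OCc1ccccc1 | intermediate
4 | N-hydroxyphthalimide (2-hydroxyisoindoline-1,3-dione) | ON1C(=O)c2ccccc2C1=O | starting material
5 | benzyl 1,3-dioxoisoindolin-2-yl butanedioate | O=C(CCC(=O)ON1C(=O)c2ccccc2C1=O)OCc1ccccc1 | intermediate
6 | (Z)-tricos-9-ene | CCCCCCCC/C=C\CCCCCCCCCCCCC | starting material
7 | benzyl hexacosanoate | CCCCCCCCCCCCCCCCCCCCCCCCCC(=O)OCc1ccccc1 | target

**Step count and risks**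

Total step count: 3. Longest linear sequence: 3 steps (1 → 3 → 5 → 7; 6 enters in the last step).

The three steps most likely to fail, in order of risk, are step 3, step 2 and step 1.

For step 3 (the proposed new step), the risks are:
- trapping of nickel before it has walked the eight positions to the chain end, which gives branched isomers of the same mass;
- reduction of the radical to benzyl propanoate, or its dimerisation to dibenzyl adipate;
- simple hydrogenation of 6 to tricosane.

Intramolecular 1,5-hydrogen transfer from the benzylic CH2 is not expected, because the ester prefers the conformation that holds that CH2 away from the radical. The linear product is a crystalline wax and can be enriched by recrystallisation from acetone.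

The fallback uses only known chemistry, sets out from 6 and comes back at 7, bypassing 5. Compound 6 is heated with Cp2Zr(H)Cl (1.5 equiv) in THF at 50 °C, where isomerising hydrozirconation walks the metal to the terminus and gives chloridobis(cyclopentadienyl)(tricosyl)zirconium F1 in the flask. This is cleaved with I2 at 0 °C to 1-iodotricosane F2, which is recrystallised to remove any secondary iodide. F2 then undergoes Giese radical conjugate addition to commercial benzyl acrylate (C=CC(=O)OCc1ccccc1, 4 equiv) with (Me3Si)3SiH and azobisisobutyronitrile in toluene at 80 °C, giving 7.

For step 2, the risks are N-acylurea formation and hydrolysis of the activated ester on silica. The fallback changes the activation from in situ carbodiimide dehydration to a preformed acyl chloride; it sets out from 3 and comes back at 5. Compound 3 is treated with oxalyl chloride and catalytic N,N-dimethylformamide in CH2Cl2 to give benzyl 4-chloro-4-oxobutanoate F3. After evaporation, F3 is added to 4 and triethylamine in CH2Cl2 at 0 °C to give 5, which is purified by crystallisation and not by chromatography.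

For step 1, the risk is small: incomplete conversion, or traces of diester and succinic acid that complicate crystallisation. The fallback reaches 3 by desymmetrisation and not by anhydride opening; it sets out from 1 and 2 and comes back at 3. Compound 1 is heated with 2.2 equiv of 2 and p-toluenesulfonic acid in toluene with azeotropic water removal to give dibenzyl butanedioate F4. F4 is mono-saponified with 1.0 equiv NaOH in THF/water at 0 °C, where the mono-carboxylate is hydrolysed much more slowly than the diester. Acidification gives 3, and the liberated benzyl alcohol is removed by extraction.

**Further compounds**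
F1 | step 3 | chloridobis(cyclopentadienyl)(tricosyl)zirconium (cyclopentadienyl rings drawn σ-bonded) | CCCCCCCCCCCCCCCCCCCCCCC[Zr](Cl)(C1C=CC=C1)C1C=CC=C1
F2 | step 3 | 1-iodotricosane | CCCCCCCCCCCCCCCCCCCCCCCI
F3 | step 2 | benzyl 4-chloro-4-oxobutanoate | O=C(Cl)CCC(=O)OCc1ccccc1
F4 | step 1 | dibenzyl butanedioate (dibenzyl succinate) | O=C(CCC(=O)OCc1ccccc1)OCc1ccccc1
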